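## Retrosynthetic overview
1. The target is epicatechin 3-O-gallate-(4β→8)-epigallocatechin 3-O-gallate-(4β→8)-catechin 3-O-gallate. The last step is hydrogenolysis of 22 benzyl ethers.
2. Both interflavan C4–C8 bonds are cut. Each upper unit is traced to a flav-3-en-3-yl gallate, the enol ester of a flavan-3-one, used as a reversed-polarity a2 (enolonium-type) synthon. C4 (α-carbon of the masked ketone) and C8 (enol-type carbon of ring A) are both innately nucleophilic.
3. Protonation at C3 anti to the 2-aryl group, followed by β-face arylation at C4, sets C3 and C4 of each upper unit in the C–C bond-forming step. Only C2 comes from the chiral pool.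
4. The enol gallates come from (+)-catechin and (−)-epigallocatechin by benzylation, oxidation and enolate O-galloylation. The bottom unit comes from the same benzylated catechin by esterification.
5. No ring is built: rings A, B and C of all three units and the galloyl rings are bought. The middle–bottom bond is made first, then the top–middle bond.

Assumption: the SMILES is read as top unit 2R,3R,4β, middle unit 2R,3R,4β and bottom unit 2R,3S, and (−)-epigallocatechin is taken as a commercial green-tea catechin.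

## Route

Step 1
Reactants: 1 3,4,5-tris(benzyloxy)benzoic acid
Product: 2 3,4,5-tris(benzyloxy)benzoyl chloride
Conditions: (COCl)2, DMF (cat.), CH2Cl2, 0 °C → rt
Reagents that add atoms: oxalyl chloride, O=C(Cl)C(=O)Cl
Why: Acid chloride formation by acyl substitution through the catalytic chloroiminium (Vilsmeier-type) species; benzyl ethers are inert and no stereocentre is involved.

Step 2
Reactants: 3 (+)-catechin (2R,3S)
Product: 4 5,7,3',4'-tetra-O-benzyl-(+)-catechin (2R,3S; 3-OH free)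
Conditions: BnBr, K2CO3, DMF, 0 °C → rt, Ar
Reagents that add atoms: benzyl bromide, BrCc1ccccc1
Why: Williamson ether synthesis in which K2CO3 deprotonates only the four phenols, so the secondary 3-OH stays free and C2 and C3 are untouched.

Step 3
Reactants: 4 5,7,3',4'-tetra-O-benzyl-(+)-catechin; 2 3,4,5-tris(benzyloxy)benzoyl chloride
Product: 5 bottom unit 5,7,3',4'-tetra-O-benzyl-(+)-catechin 3-O-[3,4,5-tris(benzyloxy)benzoate] (2R,3S)
Conditions: Et3N, DMAP (cat.), CH2Cl2, 0 °C → rt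
Reagents that add atoms: none
Why: DMAP-catalysed O-acylation (nucleophilic catalysis) of the only free hydroxyl; the C3–O bond is not broken, so 2R,3S is retained.

Step 4
Reactants: 4 5,7,3',4'-tetra-O-benzyl-(+)-catechin
Product: 6 (2R)-5,7-bis(benzyloxy)-2-[3,4-bis(benzyloxy)phenyl]chroman-3-one
Conditions: Dess–Martin periodinane, CH2Cl2, 0 °C → rt
Reagents that add atoms: none
Why: Dess–Martin oxidation under near-neutral conditions erases C3 but leaves the now enolisable C2 (R) unepimerised and the benzyl ethers intact.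

Step 5
Reactants: 6 (2R)-5,7-bis(benzyloxy)-2-[3,4-bis(benzyloxy)phenyl]chroman-3-one; 2 3,4,5-tris(benzyloxy)benzoyl chloride
Product: 8 top enol gallate (2R)-5,7-bis(benzyloxy)-2-[3,4-bis(benzyloxy)phenyl]-2H-chromen-3-yl 3,4,5-tris(benzyloxy)benzoate, via potassium enolate 7 (not isolated)
Conditions: KN(SiMe3)2, THF, −78 °C (6 added to the base); then 2, −78 → −40 °C, dark
Reagents that add atoms: none
Why: Kinetic enolate formation followed by O-acylation: the hindered amide base takes a proton from the C4 methylene rather than the tertiary, oxygen-flanked C2–H, and the potassium enolate meets the hard aroyl chloride at oxygen because C4 is shielded by the peri 5-benzyloxy group, so the C3=C4 enol ester forms with C2 (R) intact.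

Step 6
Reactants: 9 (−)-epigallocatechin (2R,3R)
Product: 10 5,7,3',4',5'-penta-O-benzyl-(−)-epigallocatechin (2R,3R; 3-OH free)
Conditions: BnBr, K2CO3, DMF, 0 °C → rt, Ar
Reagents that add atoms: benzyl bromide, BrCc1ccccc1
Why: Williamson ether synthesis on the five phenols only, run under argon to protect the pyrogallol ring B from oxidation; C2 is untouched.

Step 7
Reactants: 10 5,7,3',4',5'-penta-O-benzyl-(−)-epigallocatechin
Product: 11 (2R)-5,7-bis(benzyloxy)-2-[3,4,5-tris(benzyloxy)phenyl]chroman-3-one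
Conditions: Dess–Martin periodinane, CH2Cl2, 0 °C → rt
Reagents that add atoms: none
Why: Dess–Martin oxidation as in step 4; C3 is erased and C2 (R) is kept because no base or acid strong enough for enolisation is present.

Step 8
Reactants: 11 (2R)-5,7-bis(benzyloxy)-2-[3,4,5-tris(benzyloxy)phenyl]chroman-3-one; 2 3,4,5-tris(benzyloxy)benzoyl chloride
Product: 13 middle enol gallate (2R)-5,7-bis(benzyloxy)-2-[3,4,5-tris(benzyloxy)phenyl]-2H-chromen-3-yl 3,4,5-tris(benzyloxy)benzoate, via potassium enolate 12 (not isolated)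
Conditions: KN(SiMe3)2, THF, −78 °C (11 added to the base); then 2, −78 → −40 °C, dark
Reagents that add atoms: none
Why: Kinetic C4 enolate formation and O-acylation as in step 5, giving the ring-A-conjugated enol ester with C2 (R) intact.

Step 9
Reactants: 13 middle enol gallate; 5 bottom unit
Product: 15 protected dimer octa-O-benzyl-epigallocatechin 3-O-gallate-(4β→8)-hepta-O-benzyl-catechin 3-O-gallate (upper unit 2R,3R; 2,3-cis; 3,4-trans; lower unit 2R,3S), via C4 cation 14 (not isolated)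
Conditions: HN(SO2CF3)2 (10 mol %), 5 (3 equiv), 13 added over 1 h, CH2Cl2, −78 → −45 °C, dark; then Et3N
Reagents that add atoms: none
Why: Proposed new method: C4 of 13 is the α-carbon of a masked C3 ketone and C8 of 5 is an enol-type carbon of the phloroglucinol ring, so both are innately nucleophilic; because the acyl group makes O3 a poor donor while ring A carries three alkoxy donors, the strong acid protonates the enol ester at C3 instead of C4 and turns C4 into an enolonium-type a2 acceptor (cation 14, buffered by the gallate carbonyl as a cis-fused dioxolanylium ion); the proton reaches C3 on the β face, anti to the 2-aryl group that A(1,2) strain against the 3-acyloxy group holds pseudo-axial (the same bias that sends bulky hydrides to that face of ketone 11), which sets 3R (2,3-cis); C8 of 5 then attacks C4 anti to the α-oriented gallate, which sets 4β (3,4-trans), and rearomatisation returns the proton; the closest known reaction types are the Brønsted acid catalysed Friedel–Crafts hydroarylation of electron-rich styrenes and the Lewis acid coupling of 4-alkoxyflavan-3-yl esters, which runs through the same cation with 3,4-trans selectivity.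

Step 10
Reactants: 8 top enol gallate; 15 protected dimer
Product: 17 protected trimer docosa-O-benzyl epicatechin 3-O-gallate-(4β→8)-epigallocatechin 3-O-gallate-(4β→8)-catechin 3-O-gallate, via C4 cation 16 (not isolated)
Conditions: HN(SO2CF3)2 (10 mol %), 15 (1 equiv), 8 (1.3 equiv) added over 2 h, CH2Cl2, −78 → −45 °C, dark; then Et3N
Reagents that add atoms: none
Why: Proposed new method: the same C3-protonation of an enol gallate as in step 9 makes the normally nucleophilic C4 of 8 the acceptor (cation 16) with 3R set by β-face proton delivery anti to the pseudo-axial 2-aryl group and 4β set by attack anti to the gallate; C8 of the middle unit of 15 is the only open phloroglucinol site (the bottom C8 is substituted and both C6 positions sit between two benzyloxy groups); the closest known reaction types are styrene hydroarylation and the chain extension of benzylated procyanidin dimers at the upper-unit C8 by flavan C4 cations.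

Step 11
Reactants: 17 protected trimer
Product: 18 CNP0321910.1 epicatechin 3-O-gallate-(4β→8)-epigallocatechin 3-O-gallate-(4β→8)-catechin 3-O-gallate
Conditions: H2 (1 atm), Pd(OH)2/C, THF–MeOH–H2O, rt
Reagents that add atoms: none
Why: Catalytic hydrogenolysis removes all 22 O-benzyl groups in one operation, while the gallate esters, the C2–O1 bonds, the C4–C8 bonds and all eight stereocentres are unaffected at 1 atm.

## Compound list
1 | 3,4,5-tris(benzyloxy)benzoic acid | O=C(O)c1cc(OCc2ccccc2)c(OCc2ccccc2)c(OCc2ccccc2)c1 | starting material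
2 | 3,4,5-tris(benzyloxy)benzoyl chloride | O=C(Cl)c1cc(OCc2ccccc2)c(OCc2ccccc2)c(OCc2ccccc2)c1 | intermediate
3 | (+)-catechin, (2R,3S)-2-(3,4-dihydroxyphenyl)chroman-3,5,7-triol | Oc1cc(O)c2c(c1)O[C@H](c1ccc(O)c(O)c1)[C@@H](O)C2 | starting material
4 | 5,7,3',4'-tetra-O-benzyl-(+)-catechin (2R,3S, free 3-OH) | c1ccccc1COc1cc(OCc2ccccc2)c2c(c1)O[C@H](c1ccc(OCc3ccccc3)c(OCc3ccccc3)c1)[C@@H](O)C2 | intermediate
5 | bottom unit: 5,7,3',4'-tetra-O-benzyl-(+)-catechin 3-O-[3,4,5-tris(benzyloxy)benzoate] (2R,3S) | c1ccccc1COc1cc(OCc2ccccc2)c2c(c1)O[C@H](c1ccc(OCc3ccccc3)c(OCc3ccccc3)c1)[C@@H](OC(=O)c1cc(OCc3ccccc3)c(OCc3ccccc3)c(OCc3ccccc3)c1)C2 | intermediate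
6 | (2R)-5,7-bis(benzyloxy)-2-[3,4-bis(benzyloxy)phenyl]chroman-3-one | c1ccccc1COc1cc(OCc2ccccc2)c2c(c1)O[C@H](c1ccc(OCc3ccccc3)c(OCc3ccccc3)c1)C(=O)C2 | intermediate
7 | potassium C3=C4 enolate of 6 (2R), not isolated | [K+].[O-]C1=Cc2c(OCc3ccccc3)cc(OCc3ccccc3)cc2O[C@@H]1c1ccc(OCc3ccccc3)c(OCc3ccccc3)c1 | intermediate
8 | top enol gallate: (2R)-5,7-bis(benzyloxy)-2-[3,4-bis(benzyloxy)phenyl]-2H-chromen-3-yl 3,4,5-tris(benzyloxy)benzoate | O=C(OC1=Cc2c(OCc3ccccc3)cc(OCc3ccccc3)cc2O[C@@H]1c1ccc(OCc3ccccc3)c(OCc3ccccc3)c1)c1cc(OCc3ccccc3)c(OCc3ccccc3)c(OCc3ccccc3)c1 | intermediate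
9 | (−)-epigallocatechin, (2R,3R)-2-(3,4,5-trihydroxyphenyl)chroman-3,5,7-triol | Oc1cc(O)c2c(c1)O[C@H](c1cc(O)c(O)c(O)c1)[C@H](O)C2 | starting material
10 | 5,7,3',4',5'-penta-O-benzyl-(−)-epigallocatechin (2R,3R, free 3-OH) | c1ccccc1COc1cc(OCc2ccccc2)c2c(c1)O[C@H](c1cc(OCc3ccccc3)c(OCc3ccccc3)c(OCc3ccccc3)c1)[C@H](O)C2 | intermediate
11 | (2R)-5,7-bis(benzyloxy)-2-[3,4,5-tris(benzyloxy)phenyl]chroman-3-one | c1ccccc1COc1cc(OCc2ccccc2)c2c(c1)O[C@H](c1cc(OCc3ccccc3)c(OCc3ccccc3)c(OCc3ccccc3)c1)C(=O)C2 | intermediate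
12 | potassium C3=C4 enolate of 11 (2R), not isolated | [K+].[O-]C1=Cc2c(OCc3ccccc3)cc(OCc3ccccc3)cc2O[C@@H]1c1cc(OCc3ccccc3)c(OCc3ccccc3)c(OCc3ccccc3)c1 | intermediate
13 | middle enol gallate: (2R)-5,7-bis(benzyloxy)-2-[3,4,5-tris(benzyloxy)phenyl]-2H-chromen-3-yl 3,4,5-tris(benzyloxy)benzoate | O=C(OC1=Cc2c(OCc3ccccc3)cc(OCc3ccccc3)cc2O[C@@H]1c1cc(OCc3ccccc3)c(OCc3ccccc3)c(OCc3ccccc3)c1)c1cc(OCc3ccccc3)c(OCc3ccccc3)c(OCc3ccccc3)c1 | intermediate
14 | (2R,3R)-octa-O-benzyl-epigallocatechin 3-O-gallate C4 benzylic cation (2,3-cis; in equilibrium with the cis-fused dioxolanylium form), bis(trifluoromethylsulfonyl)imide salt, not isolated | O=C(O[C@@H]1[CH+]c2c(OCc3ccccc3)cc(OCc3ccccc3)cc2O[C@@H]1c1cc(OCc3ccccc3)c(OCc3ccccc3)c(OCc3ccccc3)c1)c1cc(OCc3ccccc3)c(OCc3ccccc3)c(OCc3ccccc3)c1.O=S(=O)([N-]S(=O)(=O)C(F)(F)F)C(F)(F)F | intermediate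
15 | protected dimer: octa-O-benzyl-epigallocatechin 3-O-gallate-(4β→8)-hepta-O-benzyl-catechin 3-O-gallate (upper 2R,3R, 3,4-trans; lower 2R,3S) | O=C(O[C@@H]1[C@@H](c2c(OCc5ccccc5)cc(OCc5ccccc5)c3c2O[C@H](c2ccc(OCc5ccccc5)c(OCc5ccccc5)c2)[C@@H](OC(=O)c2cc(OCc5ccccc5)c(OCc5ccccc5)c(OCc5ccccc5)c2)C3)c2c(OCc5ccccc5)cc(OCc5ccccc5)cc2O[C@@H]1c1cc(OCc5ccccc5)c(OCc5ccccc5)c(OCc5ccccc5)c1)c1cc(OCc5ccccc5)c(OCc5ccccc5)c(OCc5ccccc5)c1 | intermediate
16 | (2R,3R)-hepta-O-benzyl-epicatechin 3-O-gallate C4 benzylic cation (2,3-cis), bis(trifluoromethylsulfonyl)imide salt, not isolated | O=C(O[C@@H]1[CH+]c2c(OCc3ccccc3)cc(OCc3ccccc3)cc2O[C@@H]1c1ccc(OCc3ccccc3)c(OCc3ccccc3)c1)c1cc(OCc3ccccc3)c(OCc3ccccc3)c(OCc3ccccc3)c1.O=S(=O)([N-]S(=O)(=O)C(F)(F)F)C(F)(F)F | intermediate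
17 | protected trimer with 22 benzyl ethers: epicatechin 3-O-gallate-(4β→8)-epigallocatechin 3-O-gallate-(4β→8)-catechin 3-O-gallate (top 2R,3R,4β; middle 2R,3R,4β; bottom 2R,3S) | O=C(O[C@@H]1[C@@H](c2c(OCc5ccccc5)cc(OCc5ccccc5)c3c2O[C@H](c2ccc(OCc5ccccc5)c(OCc5ccccc5)c2)[C@@H](OC(=O)c2cc(OCc5ccccc5)c(OCc5ccccc5)c(OCc5ccccc5)c2)C3)c2c(OCc5ccccc5)cc(OCc5ccccc5)c([C@H]3c4c(OCc5ccccc5)cc(OCc5ccccc5)cc4O[C@H](c4ccc(OCc5ccccc5)c(OCc5ccccc5)c4)[C@@H]3OC(=O)c3cc(OCc5ccccc5)c(OCc5ccccc5)c(OCc5ccccc5)c3)c2O[C@@H]1c1cc(OCc5ccccc5)c(OCc5ccccc5)c(OCc5ccccc5)c1)c1cc(OCc5ccccc5)c(OCc5ccccc5)c(OCc5ccccc5)c1 | intermediate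
18 | CNP0321910.1, epicatechin 3-O-gallate-(4β→8)-epigallocatechin 3-O-gallate-(4β→8)-catechin 3-O-gallate | O=C(O[C@@H]1[C@@H](c2c(O)cc(O)c3c2O[C@H](c2ccc(O)c(O)c2)[C@@H](OC(=O)c2cc(O)c(O)c(O)c2)C3)c2c(O)cc(O)c([C@H]3c4c(O)cc(O)cc4O[C@H](c4ccc(O)c(O)c4)[C@@H]3OC(=O)c3cc(O)c(O)c(O)c3)c2O[C@@H]1c1cc(O)c(O)c(O)c1)c1cc(O)c(O)c(O)c1 | target

## Step count and risks
Total step count: 11.
Longest linear sequence: 6 steps (9 → 10 → 11 → 13 → 15 → 17 → 18; steps 6, 7, 8, 9, 10 and 11).

**Step 9.**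
- It can fail by protonation at C4, which returns ketone 11 on work-up.
- It can fail by reversible or α-face protonation at C3, which gives 2,3-trans isomers.
- It can fail by self-condensation of 13.

The fallback sets out from 13 and comes back at 15. It separates cation formation from C–C bond formation by trapping the cation with a much better nucleophile. Treating 13 with thiophenol and HN(SO2CF3)2 (5 mol %) in CH2Cl2 at −78 °C gives octa-O-benzyl-4β-(phenylthio)-epigallocatechin 3-O-gallate F1. This is a storable donor from which any 2,3-trans isomer can be removed by chromatography. F1 is then activated thiophilically with AgBF4 in CH2Cl2 at −40 °C in the presence of 5 (3 equiv) to give 15.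

**Step 10.**
- C8 of the middle unit of 15 is hindered, so 8 may oligomerise instead.
- The acid may also cleave the interflavan bond already present.

The fallback sets out from 6 and comes back at 17. It uses a donor whose C3 centre is fixed before the coupling. Ketone 6 is reduced with LiBH(s-Bu)3 in THF at −78 °C, with hydride delivered anti to the 2-aryl group, to give 5,7,3',4'-tetra-O-benzyl-(−)-epicatechin F2. DDQ and 2-ethoxyethanol in CH2Cl2 oxidise C4 to 4β-(2-ethoxyethoxy)-5,7,3',4'-tetra-O-benzyl-epicatechin F3. Acylation with 2 (Et3N, DMAP) gives 4β-(2-ethoxyethoxy)-hepta-O-benzyl-epicatechin 3-O-gallate F4. Catalytic Me3SiOTf in CH2Cl2 at −78 °C couples F4 with 15 to give 17.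

**Step 8 (and its twin, step 5).**
- Deprotonation at C2, proton exchange between enolate and ketone, or C-acylation would cost regiochemistry or the C2 configuration.

The fallback sets out from 11 and comes back at 13. It replaces the metal enolate by an isolable silyl enol ether and a neutral acyl transfer. Soft enolisation of 11 with Me3SiOTf and Et3N in CH2Cl2 at 0 °C gives (2R)-5,7-bis(benzyloxy)-2-[3,4,5-tris(benzyloxy)phenyl]-3-(trimethylsilyloxy)-2H-chromene F5, whose regiochemistry is checked by NMR. Chloride 2 is converted with KF in MeCN into 3,4,5-tris(benzyloxy)benzoyl fluoride F6. F5 and F6 are then joined with catalytic Bu4NF in THF at −20 °C to give 13.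

Further compounds
F1 | step 9 | octa-O-benzyl-4β-(phenylthio)-epigallocatechin 3-O-gallate (2,3-cis, 3,4-trans) | O=C(O[C@@H]1[C@@H](Sc3ccccc3)c2c(OCc3ccccc3)cc(OCc3ccccc3)cc2O[C@@H]1c1cc(OCc3ccccc3)c(OCc3ccccc3)c(OCc3ccccc3)c1)c1cc(OCc3ccccc3)c(OCc3ccccc3)c(OCc3ccccc3)c1
F2 | step 10 | 5,7,3',4'-tetra-O-benzyl-(−)-epicatechin (2R,3R) | c1ccccc1COc1cc(OCc2ccccc2)c2c(c1)O[C@H](c1ccc(OCc3ccccc3)c(OCc3ccccc3)c1)[C@H](O)C2
F3 | step 10 | 4β-(2-ethoxyethoxy)-5,7,3',4'-tetra-O-benzyl-epicatechin (2,3-cis, 3,4-trans, free 3-OH) | O[C@@H]1[C@@H](OCCOCC)c2c(OCc3ccccc3)cc(OCc3ccccc3)cc2O[C@@H]1c1ccc(OCc3ccccc3)c(OCc3ccccc3)c1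
F4 | step 10 | 4β-(2-ethoxyethoxy)-hepta-O-benzyl-epicatechin 3-O-gallate (2,3-cis, 3,4-trans) | O=C(O[C@@H]1[C@@H](OCCOCC)c2c(OCc3ccccc3)cc(OCc3ccccc3)cc2O[C@@H]1c1ccc(OCc3ccccc3)c(OCc3ccccc3)c1)c1cc(OCc3ccccc3)c(OCc3ccccc3)c(OCc3ccccc3)c1
F5 | step 8 | (2R)-5,7-bis(benzyloxy)-2-[3,4,5-tris(benzyloxy)phenyl]-3-(trimethylsilyloxy)-2H-chromene | C[Si](C)(C)OC1=Cc2c(OCc3ccccc3)cc(OCc3ccccc3)cc2O[C@@H]1c1cc(OCc3ccccc3)c(OCc3ccccc3)c(OCc3ccccc3)c1
F6 | step 8 | 3,4,5-tris(benzyloxy)benzoyl fluoride | O=C(F)c1cc(OCc2ccccc2)c(OCc2ccccc2)c(OCc2ccccc2)c1
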